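**Plan**
- Retrosynthetic cuts: the C8–O acyl bond (side-chain acid), C11=C13 and C10=C14 (two methylenations), C5–C6 (ring A), C1–C2 (sp2–sp3 coupling), C7–C11 (epoxide opening).
- Forward order: ring B is made first as a 2-iodocyclohex-2-enone from cyclohexa-1,3-diene, the C2–C5 tether is coupled to C1, and ring A is then closed by the C5–C6 bond.
- Enabling feature: C5 is the vinylic CH of the C4=C5 alkene, and C6 is β (C1 is α) to C10 once the exocyclic-methylene carbon C10 is a ketone. A C5 vinyl radical can therefore close ring A 6-endo onto a 2-alkylcyclohexenone, and the same ketone lets C1 equilibrate.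
- Stereochemistry: C7/C8 come from one catalytic asymmetric epoxidation and an anti epoxide opening; C6 is relayed from C7 in the ring closure; C1 is set thermodynamically; C3' of the side chain comes from an asymmetric Morita–Baylis–Hillman reaction.
- Helpers removed later: the C10 ketone (becomes C=CH2), the bromine on C5, and the silyl and tert-butyl protecting groups.

Key step: step 9

Remark 1: cadinane numbering is used. C1/C6 are the ring-fusion carbons; ring A is C1–C2–C3–C4(=C5)–C6 with C15 on C4; ring B is C6–C7–C8–C9–C10–C1; C7 carries C11(=C13)–C12, C8 the ester oxygen, C10 carries C14. With H-6 drawn β, the target has H-1α, H-6β, H-7α and H-8β, i.e. a trans-decalin with all four ring-B substituents equatorial.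
Remark 2: the (S,S)-configured (salen)MnCl catalyst is assumed to give the (1S,6R)-oxide, by analogy with other cis-disubstituted conjugated alkenes; if the sense is opposite, the (R,R) catalyst is used.

**Fragment 1: ring B**

Step 1
Reactants: 1 cyclohexa-1,3-diene
Product: 2 (1S,6R)-7-oxabicyclo[4.1.0]hept-2-ene
Conditions: (S,S)-(salen)MnCl (cat.), NaOCl (aq, buffered), 4-phenylpyridine N-oxide, CH2Cl2, 0 °C
Reagents that add atoms: sodium hypochlorite, [Na+].[O-]Cl
Why: Jacobsen–Katsuki epoxidation of a cis-disubstituted conjugated alkene should give the monoepoxide enantioselectively, creating the two stereocentres that become C7 and C8.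

Step 2
Reactants: 2 (1S,6R)-7-oxabicyclo[4.1.0]hept-2-ene; 3 tert-butyl acetate
Product: 4 tert-butyl 2-[(1R,6R)-6-hydroxycyclohex-2-en-1-yl]acetate
Conditions: LiN(iPr)2, THF, −78 °C; Et2AlCl; then 2, −78 → −20 °C
Reagents that add atoms: none
Why: Lewis-acid-assisted SN2 opening of the vinyl epoxide by the ester enolate at the activated allylic carbon, with inversion, should give the trans relationship between the C7 carbon arm and the C8 oxygen.

Step 3
Reactants: 4 tert-butyl 2-[(1R,6R)-6-hydroxycyclohex-2-en-1-yl]acetate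
Product: 5 tert-butyl 2-[(1R,6R)-6-(triethylsilyloxy)cyclohex-2-en-1-yl]acetate
Conditions: Et3SiCl, imidazole, CH2Cl2, 0 °C
Reagents that add atoms: triethylsilyl chloride, CC[Si](Cl)(CC)CC
Why: Silylation blocks lactonization of the γ-hydroxy ester and gives a group that can later be removed in the presence of a tert-butyldiphenylsilyl ether.

Step 4
Reactants: 5 tert-butyl 2-[(1R,6R)-6-(triethylsilyloxy)cyclohex-2-en-1-yl]acetate
Product: 6 tert-butyl 2-[(1R,6R)-4-oxo-6-(triethylsilyloxy)cyclohex-2-en-1-yl]acetate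
Conditions: Rh2(cap)4 (dirhodium tetrakis(caprolactamate), cat.), t-BuOOH, K2CO3, CH2Cl2, rt
Reagents that add atoms: tert-butyl hydroperoxide, CC(C)(C)OO
Why: Catalytic allylic C–H oxidation should occur at the unhindered allylic methylene (future C10) rather than at the substituted allylic methine C7, giving the enone whose carbonyl is the future C10.

Step 5
Reactants: 6 tert-butyl 2-[(1R,6R)-4-oxo-6-(triethylsilyloxy)cyclohex-2-en-1-yl]acetate
Product: 7 tert-butyl 2-[(1R,6R)-3-iodo-4-oxo-6-(triethylsilyloxy)cyclohex-2-en-1-yl]acetate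
Conditions: I2, pyridine, CH2Cl2, 0 °C → rt
Reagents that add atoms: iodine, II
Why: Pyridine-mediated α-iodination of the cyclohexenone (conjugate addition, iodination, elimination) puts the coupling handle on C1.

**Fragment 2: tether C2–C5 with C15**

Step 6
Reactants: 8 prop-2-yn-1-ol; 9 vinylmagnesium bromide
Product: 11 (2Z)-3-bromo-2-ethenylprop-2-en-1-ol, via alkenylmagnesium chelate 10 (not isolated)
Conditions: CH2=CHMgBr (3 equiv), CuI (cat.), THF, −20 °C → rt; then N-bromosuccinimide, −40 °C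
Reagents that add atoms: N-bromosuccinimide, O=C1CCC(=O)N1Br
Why: Copper-catalysed anti-carbomagnesiation of the magnesium alkoxide of propargyl alcohol puts the vinyl group on the internal carbon and magnesium on the terminal carbon in a five-membered chelate, and bromination of the C–Mg bond with retention gives the (Z)-bromide.

Step 7
Reactants: 11 (2Z)-3-bromo-2-ethenylprop-2-en-1-ol
Product: 12 {[(2Z)-3-bromo-2-ethenylprop-2-en-1-yl]oxy}(tert-butyl)diphenylsilane
Conditions: t-BuPh2SiCl, imidazole, CH2Cl2, 0 °C → rt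
Reagents that add atoms: tert-butyl(chloro)diphenylsilane, CC(C)(C)[Si](Cl)(c1ccccc1)c1ccccc1
Why: Standard silylation of the primary allylic alcohol (future C15–OH) with a robust group.

**Assembly**

Step 8
Reactants: 12 {[(2Z)-3-bromo-2-ethenylprop-2-en-1-yl]oxy}(tert-butyl)diphenylsilane; 7 tert-butyl 2-[(1R,6R)-3-iodo-4-oxo-6-(triethylsilyloxy)cyclohex-2-en-1-yl]acetate
Product: 14 tert-butyl 2-[(1R,6R)-3-{(3Z)-4-bromo-3-[(tert-butyldiphenylsilyloxy)methyl]but-3-en-1-yl}-4-oxo-6-(triethylsilyloxy)cyclohex-2-en-1-yl]acetate, via B-alkyl-9-BBN 13 (not isolated)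
Conditions: 9-BBN, THF, 0 °C → rt; then 7, PdCl2(dppf) (cat.), AsPh3, K3PO4 (aq), DMF, rt
Reagents that add atoms: none
Why: 9-BBN should hydroborate only the terminal vinyl group (the bromo-substituted alkene is deactivated), and the B-alkyl Suzuki–Miyaura coupling should take place at the reactive C–I bond of the α-iodoenone rather than at the vinyl bromide, forming C1–C2.

Step 9
Reactants: 14 tert-butyl 2-[(1R,6R)-3-{(3Z)-4-bromo-3-[(tert-butyldiphenylsilyloxy)methyl]but-3-en-1-yl}-4-oxo-6-(triethylsilyloxy)cyclohex-2-en-1-yl]acetate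
Product: 16 trans-fused keto ester tert-butyl 15-(tert-butyldiphenylsilyloxy)-10-oxo-8α-(triethylsilyloxy)-13,14-dinorcadin-4-en-12-oate (H-1α; H-6β; H-7α), via cis-fused C1 epimer 15 (not isolated)
Conditions: Bu3SnH, AIBN (cat.), PhH (high dilution, slow addition), 80 °C; then DBU (cat.), CH2Cl2, 0 °C → rt
Reagents that add atoms: none
Why: Bu3Sn• abstracts bromine from 14 to give a σ-vinyl radical at C5 that inverts rapidly (so the alkene geometry of 14 does not matter) and adds to C6, the unsubstituted β-carbon of the 2-alkylcyclohex-2-enone, after which the tertiary α-keto radical at C1 takes hydrogen from Bu3SnH. The closest known reaction type is the tin-hydride vinyl-radical cyclization onto an enone, here in the endo mode typical of α-substituted acceptors. Ring A closes 6-endo-trig (C5 to C6); the 5-exo alternative is disfavoured because it would attack the fully substituted C1 and leave an unstabilized secondary radical. C6 is set by 1,2-induction from C7: the radical should enter anti to the CH2CO2tBu arm (the 4-substituent effect of cyclohexenones), putting C5 on the α face, trans to the arm. C1 is set by DBU equilibration α to the C10 ketone, which converts the cis-fused epimer 15 into the trans-decalone in which C2, C5, the arm and the silyloxy group are all equatorial. The step needs endo regioselectivity, facial selectivity at C6 and clean bromine abstraction; these rest on the α-tether/β-CH pattern of the enone, on the C7 stereocentre, and on the absence of other halides or radical acceptors (both acrylate units are introduced later).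

Step 10
Reactants: 16 trans-fused keto ester
Product: 17 tert-butyl 15-(tert-butyldiphenylsilyloxy)-8α-(triethylsilyloxy)-13-norcadina-4,10(14)-dien-12-oate
Conditions: Zn, CH2Br2, TiCl4, THF, 0 °C; then 16, CH2Cl2, 0 °C → rt
Reagents that add atoms: dibromomethane, BrCBr
Why: Lombardo–Takai methylenation is non-basic and ketone-selective, so the β-silyloxy ketone should be converted into the C10=C14 exocyclic alkene without elimination and without touching the ester.

Step 11
Reactants: 17 tert-butyl 15-(tert-butyldiphenylsilyloxy)-8α-(triethylsilyloxy)-13-norcadina-4,10(14)-dien-12-oate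
Product: 20 tert-butyl 15-(tert-butyldiphenylsilyloxy)-8α-(triethylsilyloxy)cadina-4,10(14),11(13)-trien-12-oate, via Mannich base 18 (not isolated), via methiodide 19 (not isolated)
Conditions: LiN(iPr)2, THF, −78 °C; CH2=NMe2 iodide (Eschenmoser's salt), −78 → 0 °C; then MeI, MeOH, rt; then NaHCO3 (aq), CH2Cl2, rt
Reagents that add atoms: N,N-dimethylmethyleneiminium iodide, C=[N+](C)C.[I-]
Why: Mannich reaction of the ester enolate, N-methylation and β-elimination of trimethylamine is the standard α-methylenation of esters and creates C11=C13.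

Step 12
Reactants: 20 tert-butyl 15-(tert-butyldiphenylsilyloxy)-8α-(triethylsilyloxy)cadina-4,10(14),11(13)-trien-12-oate
Product: 21 tert-butyl 15-(tert-butyldiphenylsilyloxy)-8α-hydroxycadina-4,10(14),11(13)-trien-12-oate
Conditions: HF·pyridine, pyridine, THF, 0 °C
Reagents that add atoms: none
Why: A secondary triethylsilyl ether should be cleaved by buffered HF much faster than the primary tert-butyldiphenylsilyl ether, and the mildly acidic medium with a tert-butyl ester should suppress lactonization.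

**Fragment 3: side-chain acid**

Step 13
Reactants: 22 (tert-butyldimethylsilyloxy)acetaldehyde; 23 1,1,1,3,3,3-hexafluoropropan-2-yl prop-2-enoate
Product: 24 1,1,1,3,3,3-hexafluoropropan-2-yl (3S)-4-(tert-butyldimethylsilyloxy)-3-hydroxy-2-methylidenebutanoate
Conditions: β-isocupreidine (cat.), DMF, −55 °C
Reagents that add atoms: none
Why: The β-isocupreidine-catalysed asymmetric Morita–Baylis–Hillman reaction of the activated acrylate should set the carbinol centre; the usual facial sense corresponds to the (S) descriptor here because CH2OSi outranks the vinyl carbon.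

Step 14
Reactants: 24 1,1,1,3,3,3-hexafluoropropan-2-yl (3S)-4-(tert-butyldimethylsilyloxy)-3-hydroxy-2-methylidenebutanoate
Product: 25 1,1,1,3,3,3-hexafluoropropan-2-yl (3S)-3,4-bis(tert-butyldimethylsilyloxy)-2-methylidenebutanoate
Conditions: t-BuMe2SiOTf, 2,6-lutidine, CH2Cl2, −78 → 0 °C
Reagents that add atoms: tert-butyldimethylsilyl triflate, CC(C)(C)[Si](C)(C)OS(=O)(=O)C(F)(F)F
Why: Silylation of the secondary allylic alcohol under non-nucleophilic conditions prevents self-acylation in the coupling.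

Step 15
Reactants: 25 1,1,1,3,3,3-hexafluoropropan-2-yl (3S)-3,4-bis(tert-butyldimethylsilyloxy)-2-methylidenebutanoate
Product: 26 (3S)-3,4-bis(tert-butyldimethylsilyloxy)-2-methylidenebutanoic acid
Conditions: LiOH, THF/H2O, 0 °C; then 1 M HCl to pH 4
Reagents that add atoms: lithium hydroxide, [Li+].[OH-]
Why: The activated hexafluoroisopropyl ester should hydrolyse under mild conditions that leave the silyl ethers and the non-acidic C3' centre untouched.

**Completion**

Step 16
Reactants: 21 tert-butyl 15-(tert-butyldiphenylsilyloxy)-8α-hydroxycadina-4,10(14),11(13)-trien-12-oate; 26 (3S)-3,4-bis(tert-butyldimethylsilyloxy)-2-methylidenebutanoic acid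
Product: 28 tert-butyl 8α-{[(3S)-3,4-bis(tert-butyldimethylsilyloxy)-2-methylidenebutanoyl]oxy}-15-(tert-butyldiphenylsilyloxy)cadina-4,10(14),11(13)-trien-12-oate, via mixed anhydride 27 (not isolated)
Conditions: 26, 2,4,6-Cl3C6H2COCl, Et3N, PhMe, rt; then 21, DMAP, PhMe, rt
Reagents that add atoms: none
Why: Yamaguchi esterification acylates hindered secondary alcohols with retention at C8 and should be faster than lactonization onto the tert-butyl ester.

Step 17
Reactants: 28 tert-butyl 8α-{[(3S)-3,4-bis(tert-butyldimethylsilyloxy)-2-methylidenebutanoyl]oxy}-15-(tert-butyldiphenylsilyloxy)cadina-4,10(14),11(13)-trien-12-oate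
Product: 30 CNP0460913.3 (8α-{[(3S)-3,4-dihydroxy-2-methylidenebutanoyl]oxy}-15-hydroxycadina-4,10(14),11(13)-trien-12-oic acid; 1S,6S,7S,8R), via trimethylsilyl ester 29 (not isolated)
Conditions: Me3SiOTf, 2,6-lutidine, CH2Cl2, 0 °C; then HF·pyridine, THF, 0 °C → rt
Reagents that add atoms: none
Why: Buffered silyl triflate converts the tert-butyl ester into a silyl ester without protic acid (the exocyclic alkene is spared), and HF·pyridine then removes all silyl groups under non-basic conditions that should avoid lactonization of the dihydroxy ester side chain.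

**Compound list**
1 | cyclohexa-1,3-diene | C1=CC=CCC1 | starting material
2 | (1S,6R)-7-oxabicyclo[4.1.0]hept-2-ene | O1[C@H]2C=CCC[C@@H]12 | intermediate
3 | tert-butyl acetate | CC(=O)OC(C)(C)C | starting material
4 | tert-butyl 2-[(1R,6R)-6-hydroxycyclohex-2-en-1-yl]acetate | CC(C)(C)OC(=O)C[C@@H]1C=CCC[C@H]1O | intermediate
5 | tert-butyl 2-[(1R,6R)-6-(triethylsilyloxy)cyclohex-2-en-1-yl]acetate | CC(C)(C)OC(=O)C[C@@H]1C=CCC[C@H]1O[Si](CC)(CC)CC | intermediate
6 | tert-butyl 2-[(1R,6R)-4-oxo-6-(triethylsilyloxy)cyclohex-2-en-1-yl]acetate | CC(C)(C)OC(=O)C[C@@H]1C=CC(=O)C[C@H]1O[Si](CC)(CC)CC | intermediate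
7 | tert-butyl 2-[(1R,6R)-3-iodo-4-oxo-6-(triethylsilyloxy)cyclohex-2-en-1-yl]acetate | CC(C)(C)OC(=O)C[C@@H]1C=C(I)C(=O)C[C@H]1O[Si](CC)(CC)CC | intermediate
8 | prop-2-yn-1-ol | C#CCO | starting material
9 | vinylmagnesium bromide | C=C[Mg]Br | starting material
10 | alkenylmagnesium chelate (4-ethenyl-2,5-dihydro-1,2-oxamagnesole) | C=CC1=C[Mg]OC1 | intermediate (not isolated)
11 | (2Z)-3-bromo-2-ethenylprop-2-en-1-ol | Br/C=C(/C=C)CO | intermediate
12 | {[(2Z)-3-bromo-2-ethenylprop-2-en-1-yl]oxy}(tert-butyl)diphenylsilane | Br/C=C(/C=C)CO[Si](c1ccccc1)(c1ccccc1)C(C)(C)C | intermediate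
13 | B-alkyl-9-BBN: 9-{(3Z)-4-bromo-3-[(tert-butyldiphenylsilyloxy)methyl]but-3-en-1-yl}-9-borabicyclo[3.3.1]nonane | Br/C=C(/CCB1C2CCCC1CCC2)CO[Si](c1ccccc1)(c1ccccc1)C(C)(C)C | intermediate (not isolated)
14 | tert-butyl 2-[(1R,6R)-3-{(3Z)-4-bromo-3-[(tert-butyldiphenylsilyloxy)methyl]but-3-en-1-yl}-4-oxo-6-(triethylsilyloxy)cyclohex-2-en-1-yl]acetate | CC(C)(C)OC(=O)C[C@@H]1C=C(CC/C(CO[Si](c2ccccc2)(c2ccccc2)C(C)(C)C)=C/Br)C(=O)C[C@H]1O[Si](CC)(CC)CC | intermediate
15 | cis-fused C1 epimer of 16 (H-1β, H-6β) | CC(C)(C)OC(=O)C[C@@H]1[C@H]2C=C(CO[Si](c3ccccc3)(c3ccccc3)C(C)(C)C)CC[C@H]2C(=O)C[C@H]1O[Si](CC)(CC)CC | intermediate (not isolated)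
16 | tert-butyl 15-(tert-butyldiphenylsilyloxy)-10-oxo-8α-(triethylsilyloxy)-13,14-dinorcadin-4-en-12-oate (trans-fused; H-1α, H-6β, H-7α) | CC(C)(C)OC(=O)C[C@@H]1[C@H]2C=C(CO[Si](c3ccccc3)(c3ccccc3)C(C)(C)C)CC[C@@H]2C(=O)C[C@H]1O[Si](CC)(CC)CC | intermediate
17 | tert-butyl 15-(tert-butyldiphenylsilyloxy)-8α-(triethylsilyloxy)-13-norcadina-4,10(14)-dien-12-oate | CC(C)(C)OC(=O)C[C@@H]1[C@H]2C=C(CO[Si](c3ccccc3)(c3ccccc3)C(C)(C)C)CC[C@@H]2C(=C)C[C@H]1O[Si](CC)(CC)CC | intermediate
18 | Mannich base: tert-butyl 13-(dimethylamino)-15-(tert-butyldiphenylsilyloxy)-8α-(triethylsilyloxy)cadina-4,10(14)-dien-12-oate (C11 epimers) | CN(C)CC(C(=O)OC(C)(C)C)[C@@H]1[C@H]2C=C(CO[Si](c3ccccc3)(c3ccccc3)C(C)(C)C)CC[C@@H]2C(=C)C[C@H]1O[Si](CC)(CC)CC | intermediate (not isolated)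
19 | methiodide of 18 (trimethylammonium iodide) | C[N+](C)(C)CC(C(=O)OC(C)(C)C)[C@@H]1[C@H]2C=C(CO[Si](c3ccccc3)(c3ccccc3)C(C)(C)C)CC[C@@H]2C(=C)C[C@H]1O[Si](CC)(CC)CC.[I-] | intermediate (not isolated)
20 | tert-butyl 15-(tert-butyldiphenylsilyloxy)-8α-(triethylsilyloxy)cadina-4,10(14),11(13)-trien-12-oate | C=C(C(=O)OC(C)(C)C)[C@@H]1[C@H]2C=C(CO[Si](c3ccccc3)(c3ccccc3)C(C)(C)C)CC[C@@H]2C(=C)C[C@H]1O[Si](CC)(CC)CC | intermediate
21 | tert-butyl 15-(tert-butyldiphenylsilyloxy)-8α-hydroxycadina-4,10(14),11(13)-trien-12-oate | C=C(C(=O)OC(C)(C)C)[C@@H]1[C@H]2C=C(CO[Si](c3ccccc3)(c3ccccc3)C(C)(C)C)CC[C@@H]2C(=C)C[C@H]1O | intermediate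
22 | (tert-butyldimethylsilyloxy)acetaldehyde | O=CCO[Si](C)(C)C(C)(C)C | starting material
23 | 1,1,1,3,3,3-hexafluoropropan-2-yl prop-2-enoate | C=CC(=O)OC(C(F)(F)F)C(F)(F)F | starting material
24 | 1,1,1,3,3,3-hexafluoropropan-2-yl (3S)-4-(tert-butyldimethylsilyloxy)-3-hydroxy-2-methylidenebutanoate | C=C(C(=O)OC(C(F)(F)F)C(F)(F)F)[C@H](O)CO[Si](C)(C)C(C)(C)C | intermediate
25 | 1,1,1,3,3,3-hexafluoropropan-2-yl (3S)-3,4-bis(tert-butyldimethylsilyloxy)-2-methylidenebutanoate | C=C(C(=O)OC(C(F)(F)F)C(F)(F)F)[C@H](O[Si](C)(C)C(C)(C)C)CO[Si](C)(C)C(C)(C)C | intermediate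
26 | (3S)-3,4-bis(tert-butyldimethylsilyloxy)-2-methylidenebutanoic acid | C=C(C(=O)O)[C@H](O[Si](C)(C)C(C)(C)C)CO[Si](C)(C)C(C)(C)C | intermediate
27 | mixed anhydride of 26 with 2,4,6-trichlorobenzoic acid | C=C(C(=O)OC(=O)c1c(Cl)cc(Cl)cc1Cl)[C@H](O[Si](C)(C)C(C)(C)C)CO[Si](C)(C)C(C)(C)C | intermediate (not isolated)
28 | tert-butyl 8α-{[(3S)-3,4-bis(tert-butyldimethylsilyloxy)-2-methylidenebutanoyl]oxy}-15-(tert-butyldiphenylsilyloxy)cadina-4,10(14),11(13)-trien-12-oate | C=C(C(=O)OC(C)(C)C)[C@@H]1[C@H]2C=C(CO[Si](c3ccccc3)(c3ccccc3)C(C)(C)C)CC[C@@H]2C(=C)C[C@H]1OC(=O)C(=C)[C@H](O[Si](C)(C)C(C)(C)C)CO[Si](C)(C)C(C)(C)C | intermediate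
29 | trimethylsilyl ester corresponding to 28 | C=C(C(=O)O[Si](C)(C)C)[C@@H]1[C@H]2C=C(CO[Si](c3ccccc3)(c3ccccc3)C(C)(C)C)CC[C@@H]2C(=C)C[C@H]1OC(=O)C(=C)[C@H](O[Si](C)(C)C(C)(C)C)CO[Si](C)(C)C(C)(C)C | intermediate (not isolated)
30 | CNP0460913.3, (1S,6S,7S,8R)-8-{[(3S)-3,4-dihydroxy-2-methylidenebutanoyl]oxy}-15-hydroxycadina-4,10(14),11(13)-trien-12-oic acid | C=C(C(=O)O)[C@@H]1[C@H]2C=C(CO)CC[C@@H]2C(=C)C[C@H]1OC(=O)C(=C)[C@H](O)CO | target

**Step count and risks**
Total steps: 17. Longest linear sequence: 12 (steps 1–5, 8–12, 16, 17).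

Most likely to fail:

1. Step 9. The facial selectivity at C6 may be poor: the silyloxy group on C8 can oppose the directing effect of the C7 arm, so part of the material may cyclize syn to the arm, and premature reduction of the vinyl radical is also possible. The fallback replaces kinetic by thermodynamic control and runs from 11 and 7 back to 16. The unprotected bromodienol 11 is hydroborated (9-BBN, 2 equiv) and coupled with 7 as in step 8 to give tert-butyl 2-[(1R,6R)-3-[(3Z)-4-bromo-3-(hydroxymethyl)but-3-en-1-yl]-4-oxo-6-(triethylsilyloxy)cyclohex-2-en-1-yl]acetate F1. Bu3SnH/AIBN cyclization gives the bicyclic keto alcohol (mixture at C1 and C6) F2. MnO2 oxidizes the allylic alcohol, and DBU then equilibrates both ring-fusion centres (C1 α to the ketone, C6 γ to the enal through its dienol) to the all-equatorial trans-fused keto enal F3. NaBH4 at −78 °C reduces only the aldehyde to the trans-fused keto alcohol F4, and t-BuPh2SiCl/imidazole returns to 16.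

2. Step 2. The enolate may attack in the SN2' sense or at the non-allylic epoxide carbon, and the alkoxide formed may lactonize. The fallback runs from 2 back to 5 and uses an alkynylalane, a reagent class with established allylic SN2 selectivity on vinyl epoxides. Et2AlC≡CSiMe3 (from Me3SiC≡CH, BuLi, Et2AlCl) opens 2 with inversion to (1R,2S)-2-[(trimethylsilyl)ethynyl]cyclohex-3-en-1-ol F5. Et3SiCl/imidazole gives triethyl{[(1R,2S)-2-[(trimethylsilyl)ethynyl]cyclohex-3-en-1-yl]oxy}silane F6. Hydroboration of the silylalkyne with dicyclohexylborane followed by NaOH/H2O2 gives 2-[(1R,6R)-6-(triethylsilyloxy)cyclohex-2-en-1-yl]acetic acid F7, and Boc2O, DMAP, tert-butanol gives 5.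

3. Step 4. Hydrogen abstraction at the allylic methine C7 instead of the methylene would give transposed or over-oxidized enones. The fallback runs from 5 back to 6 and replaces the radical C–H oxidation by a pericyclic one. SeO2 (cat.)/t-BuOOH (ene reaction then [2,3] shift, with its CH2 > CH preference) hydroxylates the methylene to tert-butyl 2-[(1R,6R)-4-hydroxy-6-(triethylsilyloxy)cyclohex-2-en-1-yl]acetate (epimers at the carbinol) F8, and MnO2 oxidizes this allylic alcohol to 6.

Further compounds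
F1 | step 9 | tert-butyl 2-[(1R,6R)-3-[(3Z)-4-bromo-3-(hydroxymethyl)but-3-en-1-yl]-4-oxo-6-(triethylsilyloxy)cyclohex-2-en-1-yl]acetate | CC(C)(C)OC(=O)C[C@@H]1C=C(CC/C(CO)=C/Br)C(=O)C[C@H]1O[Si](CC)(CC)CC
F2 | step 9 | tert-butyl 15-hydroxy-10-oxo-8α-(triethylsilyloxy)-13,14-dinorcadin-4-en-12-oate, mixture at C1 and C6 | CC(C)(C)OC(=O)C[C@@H]1C2C=C(CO)CCC2C(=O)C[C@H]1O[Si](CC)(CC)CC
F3 | step 9 | tert-butyl 10,15-dioxo-8α-(triethylsilyloxy)-13,14-dinorcadin-4-en-12-oate (trans-fused; H-1α, H-6β) | CC(C)(C)OC(=O)C[C@@H]1[C@H]2C=C(C=O)CC[C@@H]2C(=O)C[C@H]1O[Si](CC)(CC)CC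
F4 | step 9 | tert-butyl 15-hydroxy-10-oxo-8α-(triethylsilyloxy)-13,14-dinorcadin-4-en-12-oate (trans-fused; H-1α, H-6β) | CC(C)(C)OC(=O)C[C@@H]1[C@H]2C=C(CO)CC[C@@H]2C(=O)C[C@H]1O[Si](CC)(CC)CC
F5 | step 2 | (1R,2S)-2-[(trimethylsilyl)ethynyl]cyclohex-3-en-1-ol | C[Si](C)(C)C#C[C@@H]1C=CCC[C@H]1O
F6 | step 2 | triethyl{[(1R,2S)-2-[(trimethylsilyl)ethynyl]cyclohex-3-en-1-yl]oxy}silane | C[Si](C)(C)C#C[C@@H]1C=CCC[C@H]1O[Si](CC)(CC)CC
F7 | step 2 | 2-[(1R,6R)-6-(triethylsilyloxy)cyclohex-2-en-1-yl]acetic acid | OC(=O)C[C@@H]1C=CCC[C@H]1O[Si](CC)(CC)CC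
F8 | step 4 | tert-butyl 2-[(1R,6R)-4-hydroxy-6-(triethylsilyloxy)cyclohex-2-en-1-yl]acetate (carbinol epimers) | CC(C)(C)OC(=O)C[C@@H]1C=CC(O)C[C@H]1O[Si](CC)(CC)CC
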